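**Retrosynthetic overview**
- The target comes from NaBH4 reduction of the trans-cyclopropanecarbaldehyde; the cyclopropane is the only ring and is closed last.
- The ring bond C1–C3 comes from a 3-exo-tet alkylation of an aldehyde enolate by an allylic phosphate (inversion at C3), both unmasked from one γ-lactol.
- The C2–C3 bond (quaternary C2 next to the C3 carbinol) comes from a homoaldol addition: a sparteine-controlled, titanated geranylgeranyl carbamate (homoenolate equivalent, reacting at its C3) adds to geranylgeranial. The (E)-olefin geometry is translated into relative configuration through a chair transition state.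
- Both C20 halves come from (2E,6E,10E)-geranylgeraniol.

Assumption: geranylgeraniol of high (2E) purity is the only terpenoid feedstock; ring numbering is C1 (CH2OH-bearing), C2 (quaternary), C3 (alkenyl-bearing); the target is (1R,2R,3R).

**Step 1**
Reactants: 1 (2E,6E,10E)-geranylgeraniol; 2 N,N-diisopropylcarbamoyl chloride
Product: 3 (2E,6E,10E)-geranylgeranyl N,N-diisopropylcarbamate
Conditions: NaH, THF, 0 °C → reflux
Reagents that add atoms: N,N-diisopropylcarbamoyl chloride (2), CC(C)N(C(C)C)C(Cl)=O
Why: O-carbamoylation of the sodium alkoxide (acyl substitution) installs the hindered carbamate that later directs and stabilises α-lithiation; no stereocentre is formed and the olefins are untouched.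

**Step 2**
Reactants: 1 (2E,6E,10E)-geranylgeraniol
Product: 4 (2E,6E,10E)-geranylgeranial
Conditions: activated MnO2 (excess), hexane, 20 °C
Reagents that add atoms: none
Why: Allylic oxidation with MnO2 is selective for the allylic alcohol and keeps the (2E) geometry.

**Step 3**
Reactants: 3 geranylgeranyl N,N-diisopropylcarbamate; 4 geranylgeranial
Product: 7 (1Z,3S,4R,5E,9E,13E)-4-hydroxy-3,6,10,14,18-pentamethyl-3-[(3E,7E)-4,8,12-trimethyltrideca-3,7,11-trien-1-yl]nonadeca-1,5,9,13,17-pentaen-1-yl N,N-diisopropylcarbamate, via lithiated carbamate sparteine complex 5 (not isolated), via allyltitanium reagent 6 (not isolated)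
Conditions: n-BuLi, (−)-sparteine, toluene, −78 °C; Ti(OiPr)4 (3 equiv), −78 °C; then 4, −78 → −30 °C; aq. NH4Cl
Reagents that add atoms: none
Why: Hoppe homoaldol reaction, in which the metallated O-allyl carbamate is a homoenolate equivalent whose C3 (the future β-carbon of an aldehyde) attacks the aldehyde carbon of 4: pro-S deprotonation gives (S)-5, invertive Li→Ti exchange gives (R)-6, and 6 adds through a chair Zimmerman–Traxler transition state (aldehyde substituent equatorial, E-positioned chain equatorial, Z-positioned methyl axial), so the olefin geometry sets the quaternary centre (3S) anti to the carbinol (4R) and the C1 configuration of 6 sets the absolute sense.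

**Step 4**
Reactants: 7 homoaldol adduct
Product: 9 (4S,5R)-4-methyl-5-[(1E,5E,9E)-2,6,10,14-tetramethylpentadeca-1,5,9,13-tetraen-1-yl]-4-[(3E,7E)-4,8,12-trimethyltrideca-3,7,11-trien-1-yl]oxolan-2-ol (lactol; anomer mixture), via dilithium enolate alkoxide 8 (not isolated)
Conditions: MeLi (3.3 equiv), Et2O–THF, −78 → 20 °C; aq. NH4Cl
Reagents that add atoms: none
Why: MeLi attacks the enol carbamate carbonyl and expels the aldehyde enolate (acyl substitution with an enolate leaving group), protonation gives the γ-hydroxy aldehyde that closes to lactol 9 without touching either stereocentre; isolating 9 removes the amide-derived enolate and excess MeLi so that the next step can use exactly one equivalent of phosphorylating agent.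

**Step 5**
Reactants: 9 lactol; 10 diethyl chlorophosphate
Product: 14 prephytoene alcohol [(1R,2R,3R)-2-methyl-3-[(1E,5E,9E)-2,6,10,14-tetramethylpentadeca-1,5,9,13-tetraen-1-yl]-2-[(3E,7E)-4,8,12-trimethyltrideca-3,7,11-trien-1-yl]cyclopropyl]methanol, via dilithium enolate alkoxide mixture 11 (not isolated), via lithium enolate phosphate 12 (not isolated), via cyclopropanecarbaldehyde 13 (not isolated)
Conditions: LiN(SiMe3)2 (2.2 equiv), THF, −78 → −20 °C; ClP(O)(OEt)2 (1.05 equiv), −78 → 0 °C; then MeOH, NaBH4, 0 °C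
Reagents that add atoms: none
Why: Proposed new method: two equivalents of base drain the lactolate through its ring–chain equilibrium into the open alkoxide–enolate 11, and one equivalent of ClP(O)(OEt)2 ends up on the alkoxide oxygen (directly, or by O→O phosphoryl transfer from any enol phosphate because the enolate is the better leaving group). The enolate carbon of 12 then displaces the allylic phosphate in a 3-exo-tet SN2 with inversion at the carbinol carbon, which puts the alkenyl group cis to the long chain, and the formyl group settles trans to the alkenyl group and therefore cis to methyl. NaBH4 finally reduces 13 in the same flask. The closest known reaction type is the base-induced γ-elimination of γ-halo or γ-sulfonyloxy carbonyl compounds to cyclopropyl carbonyls (cyclopropyl methyl ketone and chrysanthemate ring closures).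

**Compound list**
1 | (2E,6E,10E)-geranylgeraniol | CC(C)=CCC/C(C)=C/CC/C(C)=C/CC/C(C)=C/CO | starting material
2 | N,N-diisopropylcarbamoyl chloride | CC(C)N(C(C)C)C(Cl)=O | starting material
3 | (2E,6E,10E)-geranylgeranyl N,N-diisopropylcarbamate | CC(C)=CCC/C(C)=C/CC/C(C)=C/CC/C(C)=C/COC(=O)N(C(C)C)C(C)C | intermediate
4 | (2E,6E,10E)-geranylgeranial | CC(C)=CCC/C(C)=C/CC/C(C)=C/CC/C(C)=C/C=O | intermediate
5 | (S)-1-lithio derivative of 3, as its (−)-sparteine complex | CC(C)=CCC/C(C)=C/CC/C(C)=C/CC/C(C)=C/[C@H]([Li])OC(=O)N(C(C)C)C(C)C | intermediate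
6 | (R)-1-(triisopropoxytitanio) derivative of 3 | CC(C)=CCC/C(C)=C/CC/C(C)=C/CC/C(C)=C/[C@@H]([Ti](OC(C)C)(OC(C)C)OC(C)C)OC(=O)N(C(C)C)C(C)C | intermediate
7 | (1Z,3S,4R)-homoaldol adduct (γ-hydroxy enol carbamate) | CC(C)=CCC/C(C)=C/CC/C(C)=C/CC/C(C)=C/[C@@H](O)[C@@](C)(CC/C=C(\C)CC/C=C(\C)CCC=C(C)C)/C=C\OC(=O)N(C(C)C)C(C)C | intermediate
8 | dilithium (Z)-enolate alkoxide from 7 | CC(C)=CCC/C(C)=C/CC/C(C)=C/CC/C(C)=C/[C@@H](O[Li])[C@@](C)(CC/C=C(\C)CC/C=C(\C)CCC=C(C)C)/C=C\O[Li] | intermediate
9 | (4S,5R)-lactol (oxolan-2-ol, anomer mixture) | CC(C)=CCC/C(C)=C/CC/C(C)=C/CC/C(C)=C/[C@H]1OC(O)C[C@]1(C)CC/C=C(\C)CC/C=C(\C)CCC=C(C)C | intermediate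
10 | diethyl chlorophosphate | CCOP(=O)(Cl)OCC | starting material
11 | dilithium enolate alkoxide from 9 (same constitution as 8, enolate E/Z mixture) | CC(C)=CCC/C(C)=C/CC/C(C)=C/CC/C(C)=C/[C@@H](O[Li])[C@@](C)(CC/C=C(\C)CC/C=C(\C)CCC=C(C)C)C=CO[Li] | intermediate
12 | lithium enolate of the allylic diethyl phosphate | CC(C)=CCC/C(C)=C/CC/C(C)=C/CC/C(C)=C/[C@@H](OP(=O)(OCC)OCC)[C@@](C)(CC/C=C(\C)CC/C=C(\C)CCC=C(C)C)C=CO[Li] | intermediate
13 | (1R,2R,3R)-cyclopropane-1-carbaldehyde | CC(C)=CCC/C(C)=C/CC/C(C)=C/CC/C(C)=C/[C@@H]1[C@@H](C=O)[C@]1(C)CC/C=C(\C)CC/C=C(\C)CCC=C(C)C | intermediate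
14 | prephytoene alcohol, (1R,2R,3R) | CC(C)=CCC/C(C)=C/CC/C(C)=C/CC/C(C)=C/[C@@H]1[C@@H](CO)[C@]1(C)CC/C=C(\C)CC/C=C(\C)CCC=C(C)C | target

**Step count and risks**
Total: 5 steps. Longest linear sequence: 4 steps (1 → 3 → 7 → 9 → 14); step 2 is the one-step branch.

Most likely to fail:

- Step 3. The enantioselectivity depends on the lithiated 3,3-disubstituted allyl carbamate holding its configuration until titanation, on the carbamoyloxy group staying endo, and on (−)-sparteine giving the (S)-lithium compound as it does for simpler carbamates. This sense of induction is assumed by analogy and has not been verified for this substrate. The fallback sets out from 1 (and uses 4) and returns at 9. It replaces the chiral lithium/titanium reagent by a catalytic allylboration: B2pin2 with Pd(MeCN)4(BF4)2 (cat.) in DMSO–MeOH converts 1 into geranylgeranyl pinacolboronate F1. F1 adds to 4 under (S)-TRIP phosphoric acid catalysis (same chair transition state, again anti; the catalyst enantiomer is an expectation to be checked) to give homoallylic alcohol F2. 9-BBN then NaBO3 hydroborates only the monosubstituted vinyl group, giving 1,4-diol F3, and TEMPO/PhI(OAc)2 (1.1 equiv) oxidises the primary alcohol to lactol 9.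

- Step 5. The lactolate may be phosphorylated before it opens, the enolate may O-alkylate to a 2-alkenyl-2,3-dihydrofuran, the allylic phosphate may ionise, and any cis-aldehyde would undergo retro-Claisen ring expansion. The fallback sets out from 9 and returns at 13. It moves the ring closure to an amide enolate: TEMPO/PhI(OAc)2 (excess) oxidises 9 to γ-lactone F4, and Me2AlN(OMe)Me opens it to hydroxy Weinreb amide F5. n-BuLi then ClP(O)(OEt)2 gives allylic phosphate F6, which LiN(SiMe3)2 closes with inversion to cyclopropane Weinreb amide F7. LiAlH4 at −78 °C gives aldehyde 13, which is reduced with NaBH4 as in step 5.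

- Step 4. MeLi may attack the hindered carbamate too slowly, and the lithium alkoxide may instead take the carbamoyl group by O→O migration. The fallback sets out from 7 and returns at 9. It switches from nucleophilic cleavage to electrophilic activation of the enol double bond: MeOH with catalytic MeSO3H at 20 °C protonates the enol carbamate, the γ-hydroxyl traps the oxocarbenium ion, and exchange gives lactol methyl ether F8. AcOH/THF/H2O then hydrolyses F8 to 9.

**Further compounds**
F1 | step 3 | 2-[(2E,6E,10E)-geranylgeranyl]-4,4,5,5-tetramethyl-1,3,2-dioxaborolane | CC(C)=CCC/C(C)=C/CC/C(C)=C/CC/C(C)=C/CB1OC(C)(C)C(C)(C)O1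
F2 | step 3 | (3S,4R,5E,9E,13E)-3,6,10,14,18-pentamethyl-3-[(3E,7E)-4,8,12-trimethyltrideca-3,7,11-trien-1-yl]nonadeca-1,5,9,13,17-pentaen-4-ol | CC(C)=CCC/C(C)=C/CC/C(C)=C/CC/C(C)=C/[C@@H](O)[C@@](C)(CC/C=C(\C)CC/C=C(\C)CCC=C(C)C)C=C
F3 | step 3 | (3S,4R)-1,4-diol from hydroboration of F2 | CC(C)=CCC/C(C)=C/CC/C(C)=C/CC/C(C)=C/[C@@H](O)[C@@](C)(CC/C=C(\C)CC/C=C(\C)CCC=C(C)C)CCO
F4 | step 5 | (4S,5R)-γ-lactone (oxolan-2-one) from 9 | CC(C)=CCC/C(C)=C/CC/C(C)=C/CC/C(C)=C/[C@H]1OC(=O)C[C@]1(C)CC/C=C(\C)CC/C=C(\C)CCC=C(C)C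
F5 | step 5 | (3S,4R)-4-hydroxy Weinreb amide | CC(C)=CCC/C(C)=C/CC/C(C)=C/CC/C(C)=C/[C@@H](O)[C@@](C)(CC/C=C(\C)CC/C=C(\C)CCC=C(C)C)CC(=O)N(C)OC
F6 | step 5 | allylic diethyl phosphate of F5 | CC(C)=CCC/C(C)=C/CC/C(C)=C/CC/C(C)=C/[C@@H](OP(=O)(OCC)OCC)[C@@](C)(CC/C=C(\C)CC/C=C(\C)CCC=C(C)C)CC(=O)N(C)OC
F7 | step 5 | (1R,2R,3R)-cyclopropane Weinreb amide | CC(C)=CCC/C(C)=C/CC/C(C)=C/CC/C(C)=C/[C@@H]1[C@@H](C(=O)N(C)OC)[C@]1(C)CC/C=C(\C)CC/C=C(\C)CCC=C(C)C
F8 | step 4 | (4S,5R)-2-methoxyoxolane (lactol methyl ether, anomer mixture) | CC(C)=CCC/C(C)=C/CC/C(C)=C/CC/C(C)=C/[C@H]1OC(OC)C[C@]1(C)CC/C=C(\C)CC/C=C(\C)CCC=C(C)C
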